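The easy step comes first: starting material takes up reagent and gives target.

common to all: starting material 0.50 M
- ash: reagent 0.16 M; second substrate 2.5 M; run made earlier
- larch: reagent 1.2 M; second substrate 2.5 M; run made earlier
- alpha: reagent 0.200 M; second substrate 2.50 M; time 3.0 d
- delta: reagent 0.400 M; second substrate 2.50 M; time 3.0 d
- theta: reagent 0.800 M; second substrate 2.50 M; time 3.0 d
- gamma: reagent 1.50 M; second substrate 2.50 M; time 3.0 d

| run | time / h | target / % | starting material / % |
|---|---|---|---|
| ash | 6.00 | 8 | 87 |
| ash | 20.0 | 10 | 90 |
| ash | 30.0 | 9 | 92 |
| ash | 48.0 | 8 | 90 |
| larch | 6.00 | 38 | 43 |
| larch | 20.0 | 26 | 37 |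
| larch | 30.0 | 20 | 37 |
| larch | 48.0 | 16 | 28 |

(readings scatter by 1.5 percentage points)
* amount of target at the end, in percent of the starting material charged for alpha, delta, theta, gamma, in this order
* how the row runs (falls, then rises / falls all the way / rises all the way / hardly changes / rises, then falls)
- the numbers in the tables scatter by 1.5 percentage points (one standard deviation)
- "hardly changes" means that all values lie within two and a half points (for a concentration: within two and a half percent of the largest)

The reckoning here treats that step as a pre-equilibrium between two forms, and the number to follow is the split, target over starting material, with one as the even case. Over the last 3 readings the ash run gives a split of 0.0993 and the larch run 0.605, which is the reading carried forward as the split; it is higher in larch, the run with the larger reagent charge. The reckoning here takes the split in proportion to that charge from larch, which gives 0.101, 0.202, 0.403 and 0.756 for alpha, delta, theta and gamma. Target is then split over one plus split, so this first picture rises from 9.17 % in alpha to 43.1 % in gamma.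

The second process shows in the pool, target plus starting material. In larch the pool goes from 81.0 % at 6.00 h to 44.0 % at 48.0 h, a loss of 0.0145 h⁻¹ of the pool. The reckoning takes this drain as following the target share of the pool and, as a measure of free reagent, the split. The drain is then a constant times split squared over one plus split, and larch gives the constant as 0.0637 h⁻¹. For ash this predicts a shortfall of the pool below the charge of 2.74 % at 48.0 h, and the readings show 2.00 %.

Putting the two together, the target share is multiplied by the pool left after 3.0 d. The reckoned row is 8.79 %, 14.4 %, 16.9 % and 9.68 %, which rises, then falls.

The forecast gives 9 %, 11 %, 13 % and 14 %, a row that rises all the way, and it states “High charges converge on a ceiling”.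

The flask gives 8.67 %, 12.8 %, 14.6 % and 8.77 %: the row rises, then falls.

    reagent + target → over-reaction product (k = 3.18 × 10⁻⁵ M⁻¹ s⁻¹)
    second substrate + reagent ⇌ second product (K = 0.590 M⁻¹, k = 2.98 × 10⁻⁵ M⁻¹ s⁻¹)
    starting material + reagent ⇌ target (K = 2.20 M⁻¹, k = 0.00343 M⁻¹ s⁻¹)

Gamma ends with a split of 0.654, higher than the 0.312 of theta, yet with less target, 8.77 % against 14.6 %. At the end the pool in gamma is 22.2 % of the charge, and in theta 61.4 %, while over-reaction product stands at 77.8 % in gamma. The path from reagent and target to over-reaction product is the main reason for the turn: with that path taken away, gamma holds 56.1 % of target instead of 8.77 %.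

The readings were generated by integration from invented constants, noise included.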